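**Strategy.** The route rests on cutting the CH2–CH2 bond of the 4-acyloxybut-1-ynyl chain on the 2,2′-bithiophene. The key step exploits the three-carbon unit formed by the propargylic CH2 and the two alkyne carbons attached to the thiophene ring. A prop-2-ynyl methyl carbonate is turned by copper-catalysed γ-borylation into a 1-thienylallenylboronate, whose CH2 terminus adds to formaldehyde through a cyclic SE2′ transition state. One flask thus joins carbonate, diboron and formaldehyde, makes the CH2–CH2 bond and restores the alkyne regiospecifically. The precursor is the propargylic carbonate of the bithiophene that already carries the thienylmethyl isovalerate; the second isovalerate is added last.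

Key step: step 5

Remark: the target has no stereocentre and no stereogenic double bond, so it is achiral; the structure as drawn is its only stereoisomer and no stereocontrol is needed.

**Step 1**
Reactants: 1 5′-bromo-2,2′-bithiophene-5-carbaldehyde
Product: 2 (5′-bromo-2,2′-bithiophen-5-yl)methanol
Conditions: NaBH4 (0.6 equiv), THF/MeOH (4:1), 0 °C; aq. NH4Cl
Reagents that add atoms: none
Why: Sodium borohydride reduction of the heteroaryl aldehyde is fast and chemoselective and should leave the C–Br bond and both thiophene rings untouched.

**Step 2**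
Reactants: 2 (5′-bromo-2,2′-bithiophen-5-yl)methanol; 3 3-methylbutanoyl chloride (isovaleryl chloride)
Product: 4 (5′-bromo-2,2′-bithiophen-5-yl)methyl 3-methylbutanoate
Conditions: 3 (1.2 equiv), Et3N (1.5 equiv), DMAP (5 mol %), CH2Cl2, 0 °C to rt
Reagents that add atoms: 3-methylbutanoyl chloride, CC(C)CC(=O)Cl
Why: DMAP-catalysed O-acylation (nucleophilic acyl substitution) of the primary alcohol should be fast at 0 °C, and the amine base traps HCl so that the acid-sensitive thienylmethyl C–O bond does not ionise.

**Step 3**
Reactants: 4 (5′-bromo-2,2′-bithiophen-5-yl)methyl 3-methylbutanoate; 5 prop-2-yn-1-ol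
Product: 6 [5′-(3-hydroxyprop-1-yn-1-yl)-2,2′-bithiophen-5-yl]methyl 3-methylbutanoate
Conditions: PdCl2(PPh3)2 (3 mol %), CuI (5 mol %), Et3N/THF (1:2), degassed, 50 °C
Reagents that add atoms: prop-2-yn-1-ol, C#CCO
Why: Sonogashira coupling of the 2-bromothiophene C–Br bond with the terminal alkyne should proceed under Pd/Cu catalysis, and both the free hydroxyl and the ester are tolerated.

**Step 4**
Reactants: 6 [5′-(3-hydroxyprop-1-yn-1-yl)-2,2′-bithiophen-5-yl]methyl 3-methylbutanoate; 7 methyl chloroformate
Product: 8 {5′-[3-(methoxycarbonyloxy)prop-1-yn-1-yl]-2,2′-bithiophen-5-yl}methyl 3-methylbutanoate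
Conditions: 7 (1.5 equiv), pyridine (2 equiv), CH2Cl2, 0 °C
Reagents that add atoms: methyl chloroformate, COC(=O)Cl
Why: Alkoxycarbonylation of the unhindered primary propargylic alcohol with a chloroformate and pyridine is routine and installs the leaving group needed by the copper step without touching the isovalerate.

**Step 5**
Reactants: 8 {5′-[3-(methoxycarbonyloxy)prop-1-yn-1-yl]-2,2′-bithiophen-5-yl}methyl 3-methylbutanoate; 9 bis(pinacolato)diboron; 10 formaldehyde (charged as paraformaldehyde)
Product: 13 [5′-(4-hydroxybut-1-yn-1-yl)-2,2′-bithiophen-5-yl]methyl 3-methylbutanoate, via allenylboronate 11 (not isolated), via pinacol borate ester 12 (not isolated)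
Conditions: 9 (1.1 equiv), CuOt-Bu (from CuCl/NaOt-Bu, 5 mol %), Xantphos (5 mol %), THF, rt; then (CH2O)n (5 equiv), 60 °C, sealed; aq. NH4Cl
Reagents that add atoms: formaldehyde (from paraformaldehyde), C=O
Why: The boryl-copper species formed from the copper alkoxide and 9 adds across the C≡C bond of 8 with boron on the thienyl-bearing carbon and copper next to the CH2OCO2Me carbon, and β-elimination of methyl carbonate (a formal anti-SN2′ substitution) gives allenylboronate 11. Monomeric formaldehyde released from paraformaldehyde then coordinates to boron and is attacked by the allene CH2 terminus through a six-membered closed transition state (SE2′ allenylboration), which forms the CH2–CH2 bond, returns the triple bond to its original position and leaves borate 12, hydrolysed to 13 on work-up. The closest known reaction types are the copper-catalysed γ-selective borylation of propargylic carbonates and the propargylation of aldehydes by allenylboronates. No ring is closed and no stereocentre is formed. The selectivity needed is regiochemical (but-3-ynyl alcohol rather than the isomeric 2-thienylbuta-2,3-dien-1-ol), and it is secured by two successive 1,3-transpositions: the carbonate leaving group directs boron to the distal alkyne carbon, and the cyclic boron-to-oxygen transfer forces C–C bond formation at the carbon γ to boron. The isovalerate ester and the thiophene rings should be inert to the catalytic copper alkoxide and to the neutral boronate.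

**Step 6**
Reactants: 13 [5′-(4-hydroxybut-1-yn-1-yl)-2,2′-bithiophen-5-yl]methyl 3-methylbutanoate; 3 3-methylbutanoyl chloride
Product: 14 [5′-(4-(3-methylbutanoyloxy)but-1-yn-1-yl)-2,2′-bithiophen-5-yl]methyl 3-methylbutanoate (CNP0154475.0)
Conditions: 3 (1.3 equiv), pyridine (2 equiv), DMAP (5 mol %), CH2Cl2, 0 °C to rt
Reagents that add atoms: 3-methylbutanoyl chloride, CC(C)CC(=O)Cl
Why: DMAP-catalysed acylation of the unhindered primary homopropargylic alcohol (nucleophilic acyl substitution) should complete the second isovalerate without affecting the alkyne or the first ester.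

**Compound list**
1 | 5′-bromo-2,2′-bithiophene-5-carbaldehyde | O=Cc1ccc(-c2ccc(Br)s2)s1 | starting material
2 | (5′-bromo-2,2′-bithiophen-5-yl)methanol | OCc1ccc(-c2ccc(Br)s2)s1 | intermediate
3 | 3-methylbutanoyl chloride | CC(C)CC(=O)Cl | starting material
4 | (5′-bromo-2,2′-bithiophen-5-yl)methyl 3-methylbutanoate | CC(C)CC(=O)OCc1ccc(-c2ccc(Br)s2)s1 | intermediate
5 | prop-2-yn-1-ol | C#CCO | starting material
6 | [5′-(3-hydroxyprop-1-yn-1-yl)-2,2′-bithiophen-5-yl]methyl 3-methylbutanoate | CC(C)CC(=O)OCc1ccc(-c2ccc(C#CCO)s2)s1 | intermediate
7 | methyl chloroformate | COC(=O)Cl | starting material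
8 | {5′-[3-(methoxycarbonyloxy)prop-1-yn-1-yl]-2,2′-bithiophen-5-yl}methyl 3-methylbutanoate | COC(=O)OCC#Cc1ccc(-c2ccc(COC(=O)CC(C)C)s2)s1 | intermediate
9 | bis(pinacolato)diboron | CC1(C)OB(OC1(C)C)B1OC(C)(C)C(C)(C)O1 | starting material
10 | formaldehyde (used as paraformaldehyde) | C=O | starting material
11 | {5′-[1-(4,4,5,5-tetramethyl-1,3,2-dioxaborolan-2-yl)propa-1,2-dien-1-yl]-2,2′-bithiophen-5-yl}methyl 3-methylbutanoate (allenylboronate, not isolated) | C=C=C(B1OC(C)(C)C(C)(C)O1)c1ccc(-c2ccc(COC(=O)CC(C)C)s2)s1 | intermediate
12 | {5′-[4-(4,4,5,5-tetramethyl-1,3,2-dioxaborolan-2-yloxy)but-1-yn-1-yl]-2,2′-bithiophen-5-yl}methyl 3-methylbutanoate (pinacol borate ester of 13, not isolated) | CC(C)CC(=O)OCc1ccc(-c2ccc(C#CCCOB3OC(C)(C)C(C)(C)O3)s2)s1 | intermediate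
13 | [5′-(4-hydroxybut-1-yn-1-yl)-2,2′-bithiophen-5-yl]methyl 3-methylbutanoate | CC(C)CC(=O)OCc1ccc(-c2ccc(C#CCCO)s2)s1 | intermediate
14 | [5′-(4-(3-methylbutanoyloxy)but-1-yn-1-yl)-2,2′-bithiophen-5-yl]methyl 3-methylbutanoate | CC(C)CC(=O)OCCC#Cc1ccc(-c2ccc(COC(=O)CC(C)C)s2)s1 | target

**Totals**
Total step count: 6. Longest linear sequence: 6 steps (1 to 14).

**Steps most likely to fail**

Step 5 (key step). Three processes could erode it:
- Regiochemical leakage: direct α-borylation, or boron-to-copper exchange before the addition, would pass the allenyl instead of the propargyl group to formaldehyde.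
- Protodeboronation of the allenylboronate by adventitious water at 60 °C.
- Alkoxide-mediated transesterification of the thienylmethyl ester.

The fallback changes both the metal and the way the allenyl nucleophile is made, and sets out from 8. Palladium-catalysed indium(I) umpolung (Pd(dppf)Cl2 5 mol %, InI 1.5 equiv, paraformaldehyde, THF/DMPU, rt) should ionise the propargylic carbonate to an allenylpalladium(II) methoxide. Indium(I) should reduce and transmetalate it to {5′-[1-(iodo(methoxy)indio)propa-1,2-dien-1-yl]-2,2′-bithiophen-5-yl}methyl 3-methylbutanoate F1. SE2′ addition of F1 to formaldehyde should give the indium alkoxide of the homopropargylic alcohol F2, and aqueous work-up returns to the route at 13.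

Step 3. Oxidative addition into the electron-rich bromobithiophene may be slow, which would let oxidative dimerisation of prop-2-yn-1-ol compete, and palladium or the amine may attack the thienylmethyl ester C–O bond. The fallback sets out from 1 and reorders the sequence so that the coupling is run on the formyl-activated bromide with no thienylmethyl ester present:
- Sonogashira coupling of 1 with 5 should give 5′-(3-hydroxyprop-1-yn-1-yl)-2,2′-bithiophene-5-carbaldehyde F3.
- Methyl chloroformate 7 and pyridine should give 3-(5′-formyl-2,2′-bithiophen-5-yl)prop-2-yn-1-yl methyl carbonate F4.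
- NaBH4 (THF/MeOH, −20 °C) should reduce only the aldehyde to 3-[5′-(hydroxymethyl)-2,2′-bithiophen-5-yl]prop-2-yn-1-yl methyl carbonate F5.
- Acylation with 3 (Et3N, DMAP) comes back to the route at 8.

Step 2. The electron-rich bithienylmethyl C–O bond may ionise under the acid chloride conditions, leading to chloride substitution or oligomerisation. The fallback sets out from 2 and replaces the acid chloride by the free acid under carbodiimide activation (Steglich esterification: 3-methylbutanoic acid, DCC, DMAP, CH2Cl2, 0 °C to rt). No HCl is generated, and it comes back to the route at 4; this fallback makes no compound outside the list (F0).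

**Further compounds**
F1 | step 5 | {5′-[1-(iodo(methoxy)indio)propa-1,2-dien-1-yl]-2,2′-bithiophen-5-yl}methyl 3-methylbutanoate (allenylindium, not isolated) | CC(C)CC(=O)OCc1ccc(-c2ccc(C(=C=C)[In](I)OC)s2)s1
F2 | step 5 | indium(III) iodide methoxide alkoxide of 13 (not isolated) | CC(C)CC(=O)OCc1ccc(-c2ccc(C#CCCO[In](I)OC)s2)s1
F3 | step 3 | 5′-(3-hydroxyprop-1-yn-1-yl)-2,2′-bithiophene-5-carbaldehyde | O=Cc1ccc(-c2ccc(C#CCO)s2)s1
F4 | step 3 | 3-(5′-formyl-2,2′-bithiophen-5-yl)prop-2-yn-1-yl methyl carbonate | COC(=O)OCC#Cc1ccc(-c2ccc(C=O)s2)s1
F5 | step 3 | 3-[5′-(hydroxymethyl)-2,2′-bithiophen-5-yl]prop-2-yn-1-yl methyl carbonate | COC(=O)OCC#Cc1ccc(-c2ccc(CO)s2)s1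
F0 | step 2 | none | none
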